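**Plan**

1. Numbering follows the target: hydrindane C1–C7a (C3 carries the CH2 linker, C3a is the ring-fusion CH, C4 the methyl carbinol, C7 the CHBr, C7a the methylated quaternary carbon); ring C is C1'–C6' (C1' carbinol, C3' gem-dimethyl, C4' CHBr).
2. Cuts: both C–Br bonds (to bromoalkenes, then ketones); the C1'–OH bond (to a C1'=C6' alkene through a directed epoxide); then, in one operation, the linker–C1' bond and the C2–C3 bond of ring B; last the C7a–C1 and C3a–C3 arm bonds on a cyclohexenone.
3. Forward: ring A is a bought cyclohexenone that receives a vinyl group (C3a) and a two-carbon arm (C7a); ring C is a bought cyclohexanone turned into an enol triflate; ring B is the only ring that is closed, in the flask that also joins ring C; the two bromides come last.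
4. Enabling feature: C7a and C3a are neighbours on ring A and carry, trans, a CH2CH2–metal arm (C1–C2) and a vinyl group (C3=CH2), which together are a 5-hexenyl metal; 5-exo-trig closure makes C2–C3 and leaves the metal on the exocyclic CH2, which is the linker carbon that must be bonded to C1'.
5. Stereochemistry: the (S)-silyloxy carbon of the enone directs vinyl addition and alkylation (C3a, C7a); C4 comes from equatorial methyl addition; C3 from the chair-like ring closure; C1' from epoxidation syn to a CBS-derived C4' hydroxyl; the C7 and C4' bromides from axial hydrogen-atom delivery to α-bromo radicals.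

Key step: step 14

Remark: (S)-4-(tert-butyldimethylsilyloxy)cyclohex-2-en-1-one and 7,7-dimethyl-1,4-dioxaspiro[4.5]decan-8-one are taken as catalogue compounds; the numbering above is used for all intermediates.

**Route**

Step 1
Reactants: 1 (S)-4-(tert-butyldimethylsilyloxy)cyclohex-2-en-1-one
Product: 2 (S)-4-(tert-butyldimethylsilyloxy)-2-iodocyclohex-2-en-1-one
Conditions: I2, pyridine, CH2Cl2, 0 °C to rt
Reagents that add atoms: iodine, II
Why: α-Iodination of a cyclic enone by conjugate addition of pyridine, iodination of the enolate and elimination (Baylis–Hillman-type sequence), which does not touch the silyloxy stereocentre.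

Step 2
Reactants: 2 (S)-4-(tert-butyldimethylsilyloxy)-2-iodocyclohex-2-en-1-one
Product: 3 (S)-4-(tert-butyldimethylsilyloxy)-2-methylcyclohex-2-en-1-one
Conditions: Me4Sn, Pd2(dba)3 (cat.), AsPh3, CuI, NMP, 60 °C
Reagents that add atoms: tetramethylstannane, C[Sn](C)(C)C
Why: Stille coupling of an α-iodoenone runs under neutral conditions and so spares the base-sensitive γ-silyloxy enone.

Step 3
Reactants: 3 (S)-4-(tert-butyldimethylsilyloxy)-2-methylcyclohex-2-en-1-one
Product: 5 methyl 2-[(1S,2S,3S)-3-(tert-butyldimethylsilyloxy)-2-ethenyl-1-methyl-6-oxocyclohexyl]acetate, via magnesium enolate 4 (not isolated)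
Conditions: CH2=CHMgBr, CuBr·SMe2 (cat.), THF, −78 to −30 °C; then HMPA, BrCH2CO2Me, −30 to 0 °C
Reagents that add atoms: vinylmagnesium bromide, C=C[Mg]Br; methyl bromoacetate, COC(=O)CBr
Why: Copper-catalysed conjugate addition should deliver the vinyl group anti to the neighbouring silyloxy group, and the regiodefined enolate should then be alkylated anti to the new vinyl group, which sets the quaternary carbon and the trans relation of the two arms (three-component coupling).

Step 4
Reactants: 5 methyl 2-[(1S,2S,3S)-3-(tert-butyldimethylsilyloxy)-2-ethenyl-1-methyl-6-oxocyclohexyl]acetate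
Product: 6 methyl 2-[(6S,7S,8S)-8-(tert-butyldimethylsilyloxy)-7-ethenyl-6-methyl-1,4-dioxaspiro[4.5]decan-6-yl]acetate
Conditions: Me3SiOCH2CH2OSiMe3, Me3SiOTf (cat.), CH2Cl2, −78 to −20 °C
Reagents that add atoms: 1,2-bis(trimethylsilyloxy)ethane, C[Si](C)(C)OCCO[Si](C)(C)C
Why: Silyl-transfer ketalization works on hindered ketones at low temperature and leaves the silyl ether, ester and vinyl group alone.

Step 5
Reactants: 6 methyl 2-[(6S,7S,8S)-8-(tert-butyldimethylsilyloxy)-7-ethenyl-6-methyl-1,4-dioxaspiro[4.5]decan-6-yl]acetate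
Product: 7 methyl 2-[(6S,7S,8S)-7-ethenyl-8-hydroxy-6-methyl-1,4-dioxaspiro[4.5]decan-6-yl]acetate
Conditions: HF·pyridine, pyridine, THF, 0 °C to rt
Reagents that add atoms: none
Why: Buffered fluoride cleaves the secondary silyl ether without generating an alkoxide, so the hydroxy ester cannot lactonize and the dioxolane survives.

Step 6
Reactants: 7 methyl 2-[(6S,7S,8S)-7-ethenyl-8-hydroxy-6-methyl-1,4-dioxaspiro[4.5]decan-6-yl]acetate
Product: 8 methyl 2-[(6S,7S)-7-ethenyl-6-methyl-8-oxo-1,4-dioxaspiro[4.5]decan-6-yl]acetate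
Conditions: Dess–Martin periodinane, CH2Cl2, 0 °C to rt
Reagents that add atoms: none
Why: Dess–Martin oxidation is mild enough not to epimerize the α-vinyl ketone or move its double bond into conjugation.

Step 7
Reactants: 8 methyl 2-[(6S,7S)-7-ethenyl-6-methyl-8-oxo-1,4-dioxaspiro[4.5]decan-6-yl]acetate
Product: 9 methyl 2-[(6S,7S,8R)-7-ethenyl-8-hydroxy-6,8-dimethyl-1,4-dioxaspiro[4.5]decan-6-yl]acetate
Conditions: MeMgBr, CeCl3, THF, −78 °C
Reagents that add atoms: methylmagnesium bromide, C[Mg]Br
Why: The non-basic methylcerium reagent adds to the ketone faster than to the ester and attacks equatorially, because the axial methyl group on the quaternary carbon blocks the axial path, so the hydroxyl ends axial and syn to that methyl group as in the target.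

Step 8
Reactants: 9 methyl 2-[(6S,7S,8R)-7-ethenyl-8-hydroxy-6,8-dimethyl-1,4-dioxaspiro[4.5]decan-6-yl]acetate
Product: 10 (6S,7S,8R)-7-ethenyl-6-(2-hydroxyethyl)-6,8-dimethyl-1,4-dioxaspiro[4.5]decan-8-ol
Conditions: LiAlH4, THF, 0 °C
Reagents that add atoms: none
Why: Hydride reduction of the ester gives the primary alcohol, while the ketal, alkene and tertiary alcohol are inert.

Step 9
Reactants: 10 (6S,7S,8R)-7-ethenyl-6-(2-hydroxyethyl)-6,8-dimethyl-1,4-dioxaspiro[4.5]decan-8-ol
Product: 11 (6S,7S,8R)-7-ethenyl-6-(2-iodoethyl)-6,8-dimethyl-1,4-dioxaspiro[4.5]decan-8-ol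
Conditions: I2, PPh3, imidazole, CH2Cl2, 0 °C
Reagents that add atoms: iodine, II
Why: Appel-type iodination converts only the primary alcohol, since the axial tertiary hydroxyl is too hindered to react or to close an ether onto the equatorial arm.

Step 10
Reactants: 12 7,7-dimethyl-1,4-dioxaspiro[4.5]decan-8-one
Product: 13 (S)-7,7-dimethyl-1,4-dioxaspiro[4.5]decan-8-ol
Conditions: (R)-1-methyl-3,3-diphenyltetrahydro-1H,3H-pyrrolo[1,2-c][1,3,2]oxazaborole (cat.), BH3·SMe2, THF, 0 °C
Reagents that add atoms: none
Why: Corey–Bakshi–Shibata reduction distinguishes the quaternary flank of the ketone from the methylene flank, and the (R)-catalyst should give the (S)-carbinol.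

Step 11
Reactants: 13 (S)-7,7-dimethyl-1,4-dioxaspiro[4.5]decan-8-ol
Product: 14 (S)-4-hydroxy-3,3-dimethylcyclohexan-1-one
Conditions: 1 M HCl, THF, rt
Reagents that add atoms: water, O
Why: Acid-catalysed hydrolysis of the dioxolane does not involve the carbinol carbon.

Step 12
Reactants: 14 (S)-4-hydroxy-3,3-dimethylcyclohexan-1-one
Product: 15 (S)-3,3-dimethyl-4-(triethylsilyloxy)cyclohexan-1-one
Conditions: Et3SiCl, imidazole, DMF, 0 °C to rt
Reagents that add atoms: chlorotriethylsilane, CC[Si](Cl)(CC)CC
Why: Standard silylation gives an ether that survives the enolate and organozinc steps and is removed later by dilute acid.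

Step 13
Reactants: 15 (S)-3,3-dimethyl-4-(triethylsilyloxy)cyclohexan-1-one
Product: 17 (S)-5,5-dimethyl-4-(triethylsilyloxy)cyclohex-1-en-1-yl trifluoromethanesulfonate, via lithium enolate 16 (not isolated)
Conditions: LiN(i-Pr)2, THF, −78 °C; then PhNTf2, −78 °C to rt
Reagents that add atoms: N-phenylbis(trifluoromethanesulfonimide), O=S(=O)(N(c1ccccc1)S(=O)(=O)C(F)(F)F)C(F)(F)F
Why: Kinetic deprotonation occurs at the methylene remote from the gem-dimethyl group (the other α-methylene is neopentylic), so O-triflation of the enolate fixes the double bond at C1'=C6'.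

Step 14
Reactants: 11 (6S,7S,8R)-7-ethenyl-6-(2-iodoethyl)-6,8-dimethyl-1,4-dioxaspiro[4.5]decan-8-ol; 17 (S)-5,5-dimethyl-4-(triethylsilyloxy)cyclohex-1-en-1-yl trifluoromethanesulfonate
Product: 22 coupled alkene (3S,3aS,4R,7aS)-3-{[(4S)-5,5-dimethyl-4-(triethylsilyloxy)cyclohex-1-en-1-yl]methyl}-7,7-ethylenedioxy-4,7a-dimethyloctahydro-1H-inden-4-ol, via lithium alkoxide 18 (not isolated), via open-chain alkyllithium 19 (not isolated), via cyclized alkyllithium 20 (not isolated), via alkylzinc chloride 21 (not isolated)
Conditions: 11, MeLi, Et2O/pentane, −78 °C; t-BuLi, −78 °C; TMEDA, −78 to 20 °C; ZnCl2, THF, 0 °C; then 17, Pd(PPh3)4 (cat.), THF, 50 °C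
Reagents that add atoms: none
Why: MeLi first removes the hydroxyl proton so that the primary alkyllithium made by iodine–lithium exchange with t-BuLi is not quenched internally, and on warming C2–Li adds across the vinyl group in an irreversible anionic 5-exo-trig cyclization (intramolecular carbolithiation of a 5-hexenyllithium is the closest known reaction type), which closes ring B. The closure is 5-exo because the lithium-bridged transition state reaches only the internal vinyl carbon C3, whereas 6-endo attack on the terminal CH2 is not accessible. C3 is set in a chair-like transition state in which the two ring-A bonds at C7a and C3a stay equatorial (the trans fusion is already fixed in step 3) and the terminal vinyl CH2 points away from the fully substituted C4, so the CH2Li arm ends trans to C4 and anti to the angular methyl group. The exocyclic primary carbanion is then transmetalated to zinc and joined to C1' of 17 by Negishi coupling of an alkylzinc with an alkenyl triflate under zerovalent palladium, which makes the linker–C1' bond and keeps the double bond at C1'=C6'. The step needs exchange only at the C–I bond (t-BuLi at −78 °C leaves ketal, alkoxide and alkene alone), ring closure before protonation (aprotic medium, TMEDA to speed the cyclization) and coupling before β-hydride elimination (a primary alkylzinc and a reactive triflate favour this).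

Step 15
Reactants: 22 coupled alkene (triethylsilyl ether, ethylene ketal)
Product: 23 keto diol (C7 ketone, C4 tertiary alcohol, C4' secondary alcohol, C1'=C6' alkene)
Conditions: 1 M HCl, THF, rt
Reagents that add atoms: water, O
Why: Dilute acid hydrolyses the dioxolane and the triethylsilyl ether in one operation, while the isolated trisubstituted alkene and the tertiary alcohol are stable to it.

Step 16
Reactants: 23 keto diol
Product: 24 epoxy alcohol (C1'–C6' epoxide with the oxygen cis to the C4' hydroxyl)
Conditions: VO(acac)2 (cat.), t-BuOOH, CH2Cl2, 0 °C to rt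
Reagents that add atoms: tert-butyl hydroperoxide, CC(C)(C)OO
Why: Hydroxyl-directed vanadium-catalysed epoxidation of a cyclic homoallylic alcohol delivers oxygen to the alkene face syn to the C4' hydroxyl, which fixes C1' relative to the CBS-derived centre.

Step 17
Reactants: 24 epoxy alcohol
Product: 25 tetraol (C7 and C4' secondary alcohols, C4 and C1' tertiary alcohols)
Conditions: LiAlH4, THF, 0 to 50 °C
Reagents that add atoms: none
Why: Hydride opens the trisubstituted epoxide at the secondary carbon C6' (SN2), which keeps the C1'–O bond and its configuration, and it also reduces the C7 ketone, mainly to the equatorial alcohol, whose configuration is of no consequence because it is oxidized in the next step.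

Step 18
Reactants: 25 tetraol
Product: 26 diketone diol (C7 and C4' ketones, C4 and C1' tertiary alcohols)
Conditions: Dess–Martin periodinane, CH2Cl2, rt
Reagents that add atoms: none
Why: Both secondary alcohols are oxidized and the two tertiary alcohols cannot be.

Step 19
Reactants: 26 diketone diol
Product: 28 bis(bromoalkene) (C7(Br)=C6 and C4'(Br)=C5'), via bis-hydrazone 27 (not isolated)
Conditions: N2H4·H2O, Et3N, EtOH, 80 °C; concentrate; then NBS, pyridine, 0 °C
Reagents that add atoms: N-bromosuccinimide, O=C1CCC(=O)N1Br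
Why: In the Barton vinyl halide synthesis each hydrazone is oxidized to the diazo compound and brominated with loss of N2, and because each carbonyl has a quaternary carbon on one side the proton can only be lost toward the methylene side.

Step 20
Reactants: 28 bis(bromoalkene)
Product: 29 (3S,3aS,4R,7S,7aS)-7-bromo-3-{[(1S,4S)-4-bromo-1-hydroxy-3,3-dimethylcyclohexyl]methyl}-4,7a-dimethyloctahydro-1H-inden-4-ol
Conditions: Mn(dpm)3 (cat.), PhSiH3, t-BuOOH, i-PrOH, rt
Reagents that add atoms: none
Why: Radical hydrogenation by metal-hydride hydrogen atom transfer, a reaction type that reduces haloalkenes without loss of halogen, should add H• to each CH terminus and then deliver the second hydrogen axially to each α-bromo radical from the face away from the adjacent axial methyl group (the C7a methyl for C7; the axial C3' methyl and the axial C1' hydroxyl for C4'), so both bromines end equatorial as in the target.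

**Compound list**

1 | (S)-4-(tert-butyldimethylsilyloxy)cyclohex-2-en-1-one | O=C1C=C[C@@H](O[Si](C)(C)C(C)(C)C)CC1 | starting material
2 | (S)-4-(tert-butyldimethylsilyloxy)-2-iodocyclohex-2-en-1-one | O=C1C(I)=C[C@@H](O[Si](C)(C)C(C)(C)C)CC1 | intermediate
3 | (S)-4-(tert-butyldimethylsilyloxy)-2-methylcyclohex-2-en-1-one | CC1=C[C@@H](O[Si](C)(C)C(C)(C)C)CCC1=O | intermediate
4 | bromomagnesium enolate of the vinyl adduct (vinyl trans to the silyloxy group) | CC1=C(O[Mg]Br)CC[C@H](O[Si](C)(C)C(C)(C)C)[C@H]1C=C | intermediate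
5 | methyl 2-[(1S,2S,3S)-3-(tert-butyldimethylsilyloxy)-2-ethenyl-1-methyl-6-oxocyclohexyl]acetate | COC(=O)C[C@]1(C)C(=O)CC[C@H](O[Si](C)(C)C(C)(C)C)[C@H]1C=C | intermediate
6 | methyl 2-[(6S,7S,8S)-8-(tert-butyldimethylsilyloxy)-7-ethenyl-6-methyl-1,4-dioxaspiro[4.5]decan-6-yl]acetate | COC(=O)C[C@]1(C)C2(OCCO2)CC[C@H](O[Si](C)(C)C(C)(C)C)[C@H]1C=C | intermediate
7 | methyl 2-[(6S,7S,8S)-7-ethenyl-8-hydroxy-6-methyl-1,4-dioxaspiro[4.5]decan-6-yl]acetate | COC(=O)C[C@]1(C)C2(OCCO2)CC[C@H](O)[C@H]1C=C | intermediate
8 | methyl 2-[(6S,7S)-7-ethenyl-6-methyl-8-oxo-1,4-dioxaspiro[4.5]decan-6-yl]acetate | COC(=O)C[C@]1(C)C2(OCCO2)CCC(=O)[C@H]1C=C | intermediate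
9 | methyl 2-[(6S,7S,8R)-7-ethenyl-8-hydroxy-6,8-dimethyl-1,4-dioxaspiro[4.5]decan-6-yl]acetate | COC(=O)C[C@]1(C)C2(OCCO2)CC[C@@](C)(O)[C@H]1C=C | intermediate
10 | (6S,7S,8R)-7-ethenyl-6-(2-hydroxyethyl)-6,8-dimethyl-1,4-dioxaspiro[4.5]decan-8-ol | OCC[C@]1(C)C2(OCCO2)CC[C@@](C)(O)[C@H]1C=C | intermediate
11 | (6S,7S,8R)-7-ethenyl-6-(2-iodoethyl)-6,8-dimethyl-1,4-dioxaspiro[4.5]decan-8-ol | ICC[C@]1(C)C2(OCCO2)CC[C@@](C)(O)[C@H]1C=C | intermediate
12 | 7,7-dimethyl-1,4-dioxaspiro[4.5]decan-8-one | CC1(C)CC2(CCC1=O)OCCO2 | starting material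
13 | (S)-7,7-dimethyl-1,4-dioxaspiro[4.5]decan-8-ol | CC1(C)CC2(OCCO2)CC[C@@H]1O | intermediate
14 | (S)-4-hydroxy-3,3-dimethylcyclohexan-1-one | CC1(C)CC(=O)CC[C@@H]1O | intermediate
15 | (S)-3,3-dimethyl-4-(triethylsilyloxy)cyclohexan-1-one | CC1(C)CC(=O)CC[C@@H]1O[Si](CC)(CC)CC | intermediate
16 | lithium enolate of 15 (C1'=C6') | CC1(C)CC(O[Li])=CC[C@@H]1O[Si](CC)(CC)CC | intermediate
17 | (S)-5,5-dimethyl-4-(triethylsilyloxy)cyclohex-1-en-1-yl trifluoromethanesulfonate | CC1(C)CC(OS(=O)(=O)C(F)(F)F)=CC[C@@H]1O[Si](CC)(CC)CC | intermediate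
18 | lithium alkoxide of iodide 11 | ICC[C@]1(C)C2(OCCO2)CC[C@@](C)(O[Li])[C@H]1C=C | intermediate
19 | open-chain alkyllithium (2-lithioethyl arm on the quaternary carbon; lithium alkoxide) | [Li]CC[C@]1(C)C2(OCCO2)CC[C@@](C)(O[Li])[C@H]1C=C | intermediate
20 | cyclized alkyllithium (trans-hydrindane with CH2Li on C3; 3R,3aS,4R,7aS; lithium alkoxide at C4; C7 ethylene ketal) | [Li]C[C@@H]1CC[C@]2(C)C3(OCCO3)CC[C@@](C)(O[Li])[C@@H]12 | intermediate
21 | alkylzinc chloride derived from 20 | Cl[Zn]C[C@@H]1CC[C@]2(C)C3(OCCO3)CC[C@@](C)(O[Li])[C@@H]12 | intermediate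
22 | (3S,3aS,4R,7aS)-3-{[(4S)-5,5-dimethyl-4-(triethylsilyloxy)cyclohex-1-en-1-yl]methyl}-7,7-ethylenedioxy-4,7a-dimethyloctahydro-1H-inden-4-ol | CC1(C)CC(C[C@@H]2CC[C@]3(C)C4(OCCO4)CC[C@@](C)(O)[C@@H]23)=CC[C@@H]1O[Si](CC)(CC)CC | intermediate
23 | keto diol: C7 ketone of the trans-hydrindane (3S,3aS,4R,7aS) with C4 methyl carbinol, C3–CH2 bonded to C1' of the (4'S)-4'-hydroxy-3',3'-dimethylcyclohex-1'(6')-ene | CC1(C)CC(C[C@@H]2CC[C@]3(C)C(=O)CC[C@@](C)(O)[C@@H]23)=CC[C@@H]1O | intermediate
24 | epoxy alcohol: C1'–C6' epoxide of 23 with the epoxide oxygen cis to the C4' hydroxyl | CC1(C)C[C@]2(C[C@@H]3CC[C@]4(C)C(=O)CC[C@@](C)(O)[C@@H]34)O[C@@H]2C[C@@H]1O | intermediate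
25 | tetraol: (3S,3aS,4R,7S,7aS)-hydrindane-4,7-diol carrying at C3 the [(1S,4S)-1,4-dihydroxy-3,3-dimethylcyclohexyl]methyl group | CC1(C)C[C@@](O)(C[C@@H]2CC[C@]3(C)[C@@H](O)CC[C@@](C)(O)[C@@H]23)CC[C@@H]1O | intermediate
26 | diketone diol: C7 and C4' ketones, C4 and C1' tertiary alcohols configured as in the target | CC1(C)C[C@@](O)(C[C@@H]2CC[C@]3(C)C(=O)CC[C@@](C)(O)[C@@H]23)CCC1=O | intermediate
27 | bis-hydrazone of 26 | CC1(C)C[C@@](O)(C[C@@H]2CC[C@]3(C)C(=NN)CC[C@@](C)(O)[C@@H]23)CCC1=NN | intermediate
28 | bis(bromoalkene): C7(Br)=C6 and C4'(Br)=C5', other centres as in the target | CC1(C)C[C@@](O)(C[C@@H]2CC[C@]3(C)C(Br)=CC[C@@](C)(O)[C@@H]23)CC=C1Br | intermediate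
29 | (3S,3aS,4R,7S,7aS)-7-bromo-3-{[(1S,4S)-4-bromo-1-hydroxy-3,3-dimethylcyclohexyl]methyl}-4,7a-dimethyloctahydro-1H-inden-4-ol | CC1(C)C[C@@](O)(C[C@@H]2CC[C@]3(C)[C@@H](Br)CC[C@@](C)(O)[C@@H]23)CC[C@@H]1Br | target

**Step count and risks**

Total: 20 steps. Longest linear sequence: 16 steps (steps 1–9 and 14–20, from 1); the ring C branch is steps 10–13.

Steps most likely to fail:

Step 14. The alkyllithium may be lost by proton transfer before the ring closes, or the coupling may be overtaken by β-hydride elimination. The fallback replaces the anionic closure by a radical one. It sets out from 11, which is treated with Et2Zn and catalytic PdCl2(dppf) in THF; iodine–zinc exchange then runs through the primary alkyl radical, which closes 5-exo through the same chair-like arrangement before zinc captures it. This gives the cyclized ethylzinc reagent F1 without any strongly basic intermediate, and F1 is coupled with 17 under Pd(PPh3)4 catalysis to come back to the route at 22.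

Step 20. The radical hydrogenation may lose bromine (hydrogen transfer to the wrong alkene carbon followed by β-scission), or the second hydrogen transfer may show poor facial selectivity. The fallback sets out from 26 and avoids bromoalkenes altogether. LiBH(s-Bu)3 should reduce both ketones from the equatorial side to give the diaxial diol F3, and a double Appel bromination (CBr4, PPh3) with inversion at C7 and C4' comes back at 29.

Step 19. Hydrazone formation at the two hindered carbonyls may be incomplete, azines may form, or the bromo carbocation may be captured by bromide to give gem-dibromides. The fallback sets out from 26, which is converted with KN(SiMe3)2 and PhNTf2 into the bis(enol triflate) F2 (only the methylene side of each ketone can enolize). Nickel-catalysed triflate–bromide exchange (Ni(OAc)2, 1,5-cyclooctadiene, Zn, LiBr, DMA/THF) then comes back at 28.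

**Further compounds**

F1 | step 14 | cyclized ethylzinc reagent (trans-hydrindane with CH2ZnEt on C3; ethylzinc alkoxide at C4; C7 ethylene ketal) | CC[Zn]C[C@@H]1CC[C@]2(C)C3(OCCO3)CC[C@@](C)(O[Zn]CC)[C@@H]12
F2 | step 19 | bis(enol triflate) of 26 (C7(OTf)=C6 and C4'(OTf)=C5') | CC1(C)C[C@@](O)(C[C@@H]2CC[C@]3(C)C(OS(=O)(=O)C(F)(F)F)=CC[C@@](C)(O)[C@@H]23)CC=C1OS(=O)(=O)C(F)(F)F
F3 | step 20 | diaxial diol (C7 and C4' epimer of tetraol 25) | CC1(C)C[C@@](O)(C[C@@H]2CC[C@]3(C)[C@H](O)CC[C@@](C)(O)[C@@H]23)CC[C@H]1O
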